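- A one-step world, solid substrate plus coupling partner giving target, fails on the spring run: 0.1 % target stands at 2.50 d, although 0.312 M of solid substrate has left the solid.

| flask | solid substrate | coupling partner | second substrate | remark | time |
|---|---|---|---|---|---|
| midnight | 0.75 M | 0.30 M | 0.25 M | run made earlier |  |
| spring | 0.50 M | 0.15 M | 0.25 M | run made earlier |  |
| beta | 0.50 M | 0.300 M | 0.150 M |  | 4.0 d |
| eta | 0.50 M | 0.300 M | 0.120 M |  | 4.0 d |
| alpha | 0.50 M | 0.300 M | 0.250 M |  | 4.0 d |
| gamma | 0.50 M | 0.300 M | 0.0800 M |  | 4.0 d |
| theta | 0.50 M | 0.300 M | 0.400 M |  | 4.0 d |

| run | time / d | target / % | solid substrate / % |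
|---|---|---|---|
| midnight | 0.625 | 3.6 | 57.7 |
| midnight | 1.25 | 3.8 | 55.5 |
| midnight | 1.67 | 4.3 | 54.7 |
| midnight | 2.50 | 4.8 | 54.9 |
| spring | 0.208 | 0 | 58.0 |
| spring | 0.417 | 0 | 45.4 |
| spring | 1.04 | 0 | 39.8 |
| spring | 2.50 | 0.1 | 37.5 |

(each reading ± 0.5 percentage points)

- given per volume of solution although it is solid: solid substrate
- at the start none of the solid substrate is in solution
- what has only dissolved of solid substrate counts as not reacted

- the flasks put in order of amount of target, in percent of the solid substrate charged, best first, at 4.0 d (beta / eta / alpha / gamma / theta)
- the same order at 5.0 h (beta / eta / alpha / gamma / theta)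
- the amount of target, in percent of the solid substrate charged of the flask you put first, at 4.0 d
- the amount of target, in percent of the solid substrate charged of the flask you put last, at 4.0 d

- Fastest rung: spring charges coupling partner at 0.15 M against second substrate at 0.25 M and holds 0.1 % target at its last reading, while midnight charges coupling partner at 0.30 M against second substrate at 0.25 M and holds 3.6 % at its first reading. My reading is that second substrate takes coupling partner one to one, before the first readings.
- That step, taken as settled, leaves the free partner, c(coupling partner) − c(second substrate): 0.0500 M at midnight.
- Dissolving rung: the spring solid approaches its level with a half-time of 3.10 h. Midnight, with more solid, has dissolved 0.302 M beside its target, so this level reads as a solubility.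
- Binding rung: at that level, the last three midnight readings give the bound share, target formed per free partner, as 0.645.
- My reckoning puts gamma first, with 0.220 M free partner and 28.4 % target, since its free partner is larger than eta's, and eta's larger than beta's. Alpha follows, and theta is last with 0.100 M more second substrate than partner, so about no target.
- Gamma's solid suffices, as its dissolved level plus target stays below the charge.
- At 5.0 h, longer than the dissolving half-time, I expect the same order, as these flasks share one solid charge.
- The forecast differs: beta > eta > gamma > alpha > theta, top 17 % (11 % to 24 %), low 0.1 % (0 % to 0.8 %), and beta > eta > gamma > alpha > theta at 5.0 h. Its ground: “The second substrate is probably also needed to activate the solid”.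

    starting material + coupling partner ⇌ target (K = 6.30 /M, k = 0.00130 /M/s)
    2 starting material → self-condensation product (k = 2.20 × 10⁻⁷ /M/s)
    second substrate + coupling partner → second product (k = 0.00700 /M/s)
    solid substrate ⇌ starting material, rate k4*(cs4 - [starting material]) while solid is left; crystals form when [starting material] > cs4 (solubility = 0.300 M, k = 6.30 × 10⁻⁵ /s)

- The flasks came out gamma > eta > beta > alpha > theta, and gamma > eta > beta > alpha > theta at 5.0 h, with 28.8 % in gamma and 0 % in theta. In gamma, second product formed while second substrate, the limiting reagent of that step, lasted, until about 0.663 h. Solid substrate went on passing into solution as starting material, half of that turnover done by 0.187 d, and target relaxed against starting material and coupling partner in 0.277 h, shorter than the 4.0 d run. Gamma's bound share came to 0.654. The neighbour of gamma with second substrate at 0.048 M, reckoned by the share at 32.5 %, gave 32.9 %.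

The runs are simulated on assumed constants.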